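**Retrosynthetic overview**

1. Locants: C1 = ring carbon bearing OAc; then round the eight-membered ring C2 (CH2), C3 (CHMe), C4 and C6 (cyclopropane CH, bridged by C5H2), C7 and C8 (alkene shared with the butenolide; C10 = lactone C=O on C7, C9 = OCH2 on C8), C11 (CH bearing the side chain), C12 (side-chain CHMe). The ring face carrying the C11 side chain is the lower face (it also carries OAc and C5); the C3 methyl is on the upper face.
2. Endgame: side-chain hydroperoxide by Schenck ene reaction of the prenyl-type terminus; butenolide by carbonylative lactonisation of a C7 enol triflate onto C9–OH, with C9 stored as a C1 carbonate and moved to C8 through a temporary bridging lactone; cyclopropane by 3-exo-tet alkylation of the C7 ketone enolate (through C6) with a C5 sulfonate on C4.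
3. Key disconnection: the ring bond C3–C4, made by anionic oxy-Cope ring expansion of a cis-1,2-dialkenyl-2-silyloxycyclobutanolate in which the temporary bond C1–C7 breaks.
4. Enabling feature: C3–C4 lies between C2–C1(O) and C6–C7, and C7 is an sp2 ring-fusion carbon that can be carried at the ketone level. The chain C1(O)–C2–C3–C4–C6–C7(O) is therefore the 1,6-dioxygenated retron of a 1,2-dialkenylcyclobutane-1,2-diol [3,3] shift, which also converts two alkene geometries into the C3 and C4 stereocentres under control of C11.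
5. The four-membered ring comes from acyloin condensation of a 2-alkylsuccinate made from (R)-citronellic acid (C12 bought, C11 by auxiliary alkylation). Ring order: cyclobutane (temporary) → eight-membered ring → cyclopropane → bridging lactone (temporary) → butenolide.

Key step: step 8

Assumption: (E)-3-(tributylstannyl)prop-2-en-1-ol and (Z)-1-bromoprop-1-ene are treated as purchasable; the stannane is otherwise one step from propargyl alcohol by radical hydrostannation.

**Route**

Step 1
Reactants: 1 (R)-citronellic acid [(3R)-3,7-dimethyloct-6-enoic acid]; 2 (R)-4-benzyl-1,3-oxazolidin-2-one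
Product: 4 (4R)-4-benzyl-3-[(3R)-3,7-dimethyloct-6-enoyl]-1,3-oxazolidin-2-one, via mixed pivalic anhydride 3 (not isolated)
Conditions: t-BuCOCl, Et3N, THF, −20 °C; then 2, LiCl, −20 → 23 °C
Reagents that add atoms: none
Why: N-acylation of the oxazolidinone by the mixed pivalic anhydride is the standard imide formation, and C12 is bought with 1.

Step 2
Reactants: 4; 5 methyl bromoacetate
Product: 7 (4R)-4-benzyl-3-[(2R,3R)-2-(2-methoxy-2-oxoethyl)-3,7-dimethyloct-6-enoyl]-1,3-oxazolidin-2-one, via sodium Z-enolate 6 (not isolated)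
Conditions: NaN(SiMe3)2, THF, −78 °C; then 5, −78 → −40 °C
Reagents that add atoms: none
Why: Evans alkylation, in which the chelated Z sodium enolate is alkylated by the bromoacetate on the face opposite the benzyl group, sets C11 (2R).

Step 3
Reactants: 7
Product: 8 dimethyl (2R)-2-[(2R)-6-methylhept-5-en-2-yl]butanedioate
Conditions: MeMgBr, MeOH, 0 °C; then 7, 0 → 23 °C
Reagents that add atoms: methanol, CO
Why: Transesterification of the imide with bromomagnesium methoxide cleaves the exocyclic acyl group to the methyl ester without epimerising C11 and returns the auxiliary.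

Step 4
Reactants: 8
Product: 9 (3R)-3-[(2R)-6-methylhept-5-en-2-yl]-1,2-bis(trimethylsilyloxy)cyclobut-1-ene
Conditions: Na (dispersion), Me3SiCl, toluene, 110 °C
Reagents that add atoms: chlorotrimethylsilane, C[Si](C)(C)Cl
Why: Acyloin condensation of a succinate in the presence of Me3SiCl (Rühlmann variant) closes the four-membered ring by reductive C1–C7 coupling and traps the enediolate, so that C11 is not exposed to alkoxide.

Step 5
Reactants: 9
Product: 10 (3R)-3-[(2R)-6-methylhept-5-en-2-yl]cyclobutane-1,2-dione
Conditions: Br2 (1.0 equiv), CH2Cl2, −78 °C; crude 10 used at once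
Reagents that add atoms: none
Why: Bromine oxidises the electron-rich tetrasubstituted enediol bis-silyl ether to the 1,2-dione with loss of Me3SiBr far faster than it adds to the side-chain alkene, and no base is present that could epimerise C11.

Step 6
Reactants: 11 (E)-3-(tributylstannyl)prop-2-en-1-ol
Product: 12 tert-butyldimethyl{[(E)-3-(tributylstannyl)prop-2-en-1-yl]oxy}silane
Conditions: t-BuMe2SiCl, imidazole, CH2Cl2, 23 °C
Reagents that add atoms: tert-butyldimethylsilyl chloride, CC(C)(C)[Si](C)(C)Cl
Why: Standard silylation of a primary allylic alcohol with imidazole as base.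

Step 7
Reactants: 10; 12
Product: 15 (2S,4R)-2-(tert-butyldimethylsilyloxy)-2-[(E)-3-(tert-butyldimethylsilyloxy)prop-1-enyl]-4-[(2R)-6-methylhept-5-en-2-yl]cyclobutan-1-one (alkenyl group trans to the side chain), via alkenyllithium 13 (not isolated), via lithium alkoxide 14 (not isolated)
Conditions: 12, n-BuLi, THF, −78 °C; then 10, −78 °C; then t-BuMe2SiOTf, −78 → 0 °C
Reagents that add atoms: tert-butyldimethylsilyl trifluoromethanesulfonate, CC(C)(C)[Si](C)(C)OS(=O)(=O)C(F)(F)F
Why: Tin–lithium exchange gives the E alkenyllithium, which should add once to the less hindered carbonyl (C7, remote from the side chain) and, as in additions to 3-substituted cyclobutanones, from the face opposite the side chain on the diagonal carbon; silylation of the tertiary alkoxide in the flask then fixes the C7 carbinol centre.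

Step 8
Reactants: 15; 16 (Z)-1-bromoprop-1-ene
Product: 20 eight-membered keto silyl enol ether (C1 ketone; C3 methyl on the upper face; C4 CH2OSi-t-BuMe2 on the lower face; ring-cis C6=C7 with OSi-t-BuMe2 on C7; C11 side chain on the lower face), via (Z)-prop-1-enyllithium 17 (not isolated), via lithium cyclobutanolate 18 (not isolated), via lithium enolate 19 (not isolated)
Conditions: 16, Li (2 equiv), Et2O, 0 °C; then 15, THF, −78 °C; then DMPU, −78 → 23 °C; AcOH, −78 °C
Reagents that add atoms: none
Why: (Z)-Prop-1-enyllithium adds to the strained ketone of 15 on the face opposite the C7 silyloxy group and the C11 side chain, so that the two alkenyl groups of alkoxide 18 are cis; the alkoxide then drives a charge-accelerated [3,3] sigmatropic shift (anionic oxy-Cope) through the boat transition state open to a cis-1,2-dialkenylcyclobutane, in which C3 bonds to C4 while the cyclobutane bond C1–C7 breaks, and enolate 19 is protonated at C2 by the cold acid quench. The closest known reaction is the tandem alkenyl-metal addition/oxy-Cope ring expansion of 2-alkenylcyclobutanones to cyclooct-5-enones and of 1,2-dialkenylcyclobutane-1,2-diol derivatives to cyclooctane-1,4-diones. The eight-membered ring is closed by this four-atom ring expansion (bond C3–C4 between the two alkenyl termini), and release of cyclobutane strain makes it irreversible. C3 and C4 are set by the transition-state geometry: the Z methyl group lies inside and the E CH2OSi group outside the boat, which places them trans to each other, and both are tied to C11 because the alkenyl groups sit on the cyclobutane face opposite the side chain (C4–CH2OSi ends cis and C3–Me trans to it), while the carbinol centres C1 and C7 of 18 are consumed. The step needs 1,2-addition instead of enolisation (cyclobutanones enolise reluctantly), cis placement of the alkenyl groups (both other substituents lie on the opposite face) and two oxygen functions that stay distinct: the shift delivers C1 as a lithium enolate fixed towards C2 and C7 as a silyl enol ether fixed towards C6, so C11 is never enolised.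

Step 9
Reactants: 20
Product: 21 C1 alcohol of 20 (hydroxyl on the lower face, cis to the C11 side chain)
Conditions: LiBH(s-Bu)3, THF, −78 °C
Reagents that add atoms: none
Why: Substrate-controlled ketone reduction in which the bulky hydride should approach C1 from the ring face opposite the adjacent C11 side chain, placing the new hydroxyl cis to that chain, while the silyl enol ether is inert.

Step 10
Reactants: 21
Product: 22 C1 methyl carbonate of 21
Conditions: ClCO2Me, pyridine, DMAP (cat.), CH2Cl2, 0 °C
Reagents that add atoms: methyl chloroformate, COC(=O)Cl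
Why: O-acylation of the C1 hydroxyl with a chloroformate protects it during the enolate steps and stores the future C9 carbon where the C8 enolate can later reach it.

Step 11
Reactants: 22
Product: 23 keto alcohol (C7 ketone; C4 CH2OH; C1 methyl carbonate)
Conditions: Bu4NF, AcOH, THF, 0 → 23 °C
Reagents that add atoms: none
Why: Buffered fluoride cleaves both silicon–oxygen bonds at once, so the silyl enol ether gives the C7 ketone regiospecifically and the primary silyl ether gives the C5 alcohol.

Step 12
Reactants: 23
Product: 26 bridged β-keto γ-lactone (C9 carbonyl linking C8 to the C1 oxygen on the lower face; C7 ketone; cis-fused C4–C5–C6 cyclopropane), via primary mesylate 24 (not isolated), via cyclopropyl ketone carbonate 25 (not isolated)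
Conditions: MeSO2Cl, Et3N, THF, −20 °C; then KN(SiMe3)2 (2.1 equiv), −78 → −20 °C; then KN(SiMe3)2 (1.2 equiv), −20 → 23 °C; AcOH
Reagents that add atoms: none
Why: Sulfonylation of the primary hydroxyl, 3-exo-tet alkylation of the C7 ketone enolate through C6 (γ-sulfonyloxy ketone to cyclopropyl ketone, with C6 fixed by C4 because C5 can only bridge the ring cis) and then Dieckmann-type acylation of the C8 enolate by the C1 carbonate (5-exo-trig) close the cyclopropane and carry C9 onto C8.

Step 13
Reactants: 26
Product: 27 enol triflate of 26 (C7–OSO2CF3; C7=C8 ring-cis)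
Conditions: (CF3SO2)2O, Et3N, CH2Cl2, −78 → 0 °C
Reagents that add atoms: trifluoromethanesulfonic anhydride, FC(F)(F)S(=O)(=O)OS(=O)(=O)C(F)(F)F
Why: O-triflation of the enol of the β-keto lactone (1,3-dicarbonyl to β-triflyloxy enoate) fixes the C7=C8 double bond, which the ring holds cis.

Step 14
Reactants: 27
Product: 28 diol alkenyl triflate (C1–OH; C8–CH2OH; C7–OSO2CF3)
Conditions: i-Bu2AlH (4 equiv), CH2Cl2, −78 → −20 °C
Reagents that add atoms: none
Why: Aluminium hydride reduction of the unsaturated lactone to the allylic alcohol turns C9 into CH2OH and frees the C1 hydroxyl without touching the alkenyl triflate.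

Step 15
Reactants: 28
Product: 29 hydroxy butenolide (target skeleton with C1–OH and a (2R)-6-methylhept-5-en-2-yl side chain)
Conditions: Pd(PPh3)4 (5 mol %), CO (1 atm), Bu3N, LiCl, MeCN, 65 °C
Reagents that add atoms: carbon monoxide, [C-]#[O+]
Why: Palladium-catalysed carbonylative lactonisation of a Z γ-hydroxy alkenyl triflate, in which oxidative addition to zerovalent palladium, CO insertion and capture of the acylpalladium by the C9 hydroxyl close the butenolide, the five-membered closure being favoured over attack of the more remote secondary C1 hydroxyl.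

Step 16
Reactants: 29
Product: 30 C1 acetate of 29
Conditions: Ac2O, pyridine, DMAP (cat.), CH2Cl2, 23 °C
Reagents that add atoms: acetic anhydride, CC(=O)OC(C)=O
Why: Acetylation of the only remaining hydroxyl under nucleophilic catalysis.

Step 17
Reactants: 30
Product: 31 target hydroperoxide CNP0205234.1
Conditions: O2, methylene blue (cat.), visible light, CH2Cl2, 0 °C
Reagents that add atoms: dioxygen, O=O
Why: Schenck ene reaction, in which singlet oxygen attacks only the electron-rich trisubstituted side-chain alkene (the tetrasubstituted butenolide alkene is electron-poor) and abstraction of an allylic hydrogen from the neighbouring CH2 group gives the tertiary hydroperoxide with an E double bond, the regioisomeric secondary hydroperoxide being the expected co-product to be removed by chromatography.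

**Compound list**

1 | (R)-citronellic acid, (3R)-3,7-dimethyloct-6-enoic acid | OC(=O)C[C@H](C)CCC=C(C)C | starting material
2 | (R)-4-benzyl-1,3-oxazolidin-2-one | O=C1OC[C@@H](Cc2ccccc2)N1 | starting material
3 | (3R)-3,7-dimethyloct-6-enoic pivalic anhydride | CC(C)(C)C(=O)OC(=O)C[C@H](C)CCC=C(C)C | intermediate
4 | (4R)-4-benzyl-3-[(3R)-3,7-dimethyloct-6-enoyl]-1,3-oxazolidin-2-one | O=C1OC[C@@H](Cc2ccccc2)N1C(=O)C[C@H](C)CCC=C(C)C | intermediate
5 | methyl bromoacetate | COC(=O)CBr | starting material
6 | sodium (Z)-enolate of 4 | [Na]O/C(N1[C@H](Cc2ccccc2)COC1=O)=C\[C@H](C)CCC=C(C)C | intermediate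
7 | (4R)-4-benzyl-3-[(2R,3R)-2-(2-methoxy-2-oxoethyl)-3,7-dimethyloct-6-enoyl]-1,3-oxazolidin-2-one | O=C1OC[C@@H](Cc2ccccc2)N1C(=O)[C@H](CC(=O)OC)[C@H](C)CCC=C(C)C | intermediate
8 | dimethyl (2R)-2-[(2R)-6-methylhept-5-en-2-yl]butanedioate | COC(=O)C[C@@H](C(=O)OC)[C@H](C)CCC=C(C)C | intermediate
9 | (3R)-3-[(2R)-6-methylhept-5-en-2-yl]-1,2-bis(trimethylsilyloxy)cyclobut-1-ene | C[Si](C)(C)OC1=C(O[Si](C)(C)C)C[C@@H]1[C@H](C)CCC=C(C)C | intermediate
10 | (3R)-3-[(2R)-6-methylhept-5-en-2-yl]cyclobutane-1,2-dione | O=C1C(=O)C[C@@H]1[C@H](C)CCC=C(C)C | intermediate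
11 | (E)-3-(tributylstannyl)prop-2-en-1-ol | CCCC[Sn](CCCC)(CCCC)/C=C/CO | starting material
12 | tert-butyldimethyl{[(E)-3-(tributylstannyl)prop-2-en-1-yl]oxy}silane | CCCC[Sn](CCCC)(CCCC)/C=C/CO[Si](C)(C)C(C)(C)C | intermediate
13 | (E)-3-(tert-butyldimethylsilyloxy)prop-1-enyllithium | [Li]/C=C/CO[Si](C)(C)C(C)(C)C | intermediate
14 | lithium alkoxide of the C7 mono-adduct of 10 (alkenyl group trans to the side chain) | O=C1[C@@](O[Li])(/C=C/CO[Si](C)(C)C(C)(C)C)C[C@@H]1[C@H](C)CCC=C(C)C | intermediate
15 | (2S,4R)-2-(tert-butyldimethylsilyloxy)-2-[(E)-3-(tert-butyldimethylsilyloxy)prop-1-enyl]-4-[(2R)-6-methylhept-5-en-2-yl]cyclobutan-1-one | O=C1[C@@](O[Si](C)(C)C(C)(C)C)(/C=C/CO[Si](C)(C)C(C)(C)C)C[C@@H]1[C@H](C)CCC=C(C)C | intermediate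
16 | (Z)-1-bromoprop-1-ene | C/C=C\Br | starting material
17 | (Z)-prop-1-enyllithium | C/C=C\[Li] | intermediate
18 | lithium 2-(tert-butyldimethylsilyloxy)-2-[(E)-3-(tert-butyldimethylsilyloxy)prop-1-enyl]-4-[(2R)-6-methylhept-5-en-2-yl]-1-[(Z)-prop-1-enyl]cyclobutan-1-olate (alkenyl groups cis to each other, trans to the side chain) | [Li]O[C@]1(/C=C\C)[C@@](O[Si](C)(C)C(C)(C)C)(/C=C/CO[Si](C)(C)C(C)(C)C)C[C@@H]1[C@H](C)CCC=C(C)C | intermediate
19 | lithium enolate of 20 (C1–OLi; C1=C2 and C6=C7 ring-cis) | [Li]O/C1=C/[C@@H](C)[C@H](CO[Si](C)(C)C(C)(C)C)/C=C(O[Si](C)(C)C(C)(C)C)\C[C@@H]1[C@H](C)CCC=C(C)C | intermediate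
20 | eight-membered keto silyl enol ether: C1 ketone, C3 methyl (upper face), C4 CH2OSi-t-BuMe2 (lower face), ring-cis C6=C7 with OSi-t-BuMe2 on C7, C11 (2R)-6-methylhept-5-en-2-yl (lower face) | O=C1C[C@@H](C)[C@H](CO[Si](C)(C)C(C)(C)C)/C=C(O[Si](C)(C)C(C)(C)C)\C[C@@H]1[C@H](C)CCC=C(C)C | intermediate
21 | C1 alcohol of 20 (hydroxyl on the lower face) | O[C@@H]1C[C@@H](C)[C@H](CO[Si](C)(C)C(C)(C)C)/C=C(O[Si](C)(C)C(C)(C)C)\C[C@@H]1[C@H](C)CCC=C(C)C | intermediate
22 | C1 methyl carbonate of 21 | COC(=O)O[C@@H]1C[C@@H](C)[C@H](CO[Si](C)(C)C(C)(C)C)/C=C(O[Si](C)(C)C(C)(C)C)\C[C@@H]1[C@H](C)CCC=C(C)C | intermediate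
23 | keto alcohol: C7 ketone, C4 CH2OH, C1 methyl carbonate | COC(=O)O[C@@H]1C[C@@H](C)[C@H](CO)CC(=O)C[C@@H]1[C@H](C)CCC=C(C)C | intermediate
24 | C5 methanesulfonate of 23 | COC(=O)O[C@@H]1C[C@@H](C)[C@H](COS(C)(=O)=O)CC(=O)C[C@@H]1[C@H](C)CCC=C(C)C | intermediate
25 | cyclopropyl ketone carbonate: cis-fused C4–C5–C6 cyclopropane (C5 on the lower face), C7 ketone, C1 methyl carbonate | COC(=O)O[C@@H]1C[C@@H](C)[C@@H]2C[C@@H]2C(=O)C[C@@H]1[C@H](C)CCC=C(C)C | intermediate
26 | bridged β-keto γ-lactone: C9 carbonyl links C8 to the C1 oxygen on the lower face, C7 ketone, cyclopropane as in 25 | O=C1O[C@@H]2C[C@@H](C)[C@@H]3C[C@@H]3C(=O)[C@H]1[C@@H]2[C@H](C)CCC=C(C)C | intermediate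
27 | enol triflate of 26 (C7–OSO2CF3, C7=C8 ring-cis) | O=C1O[C@@H]2C[C@@H](C)[C@@H]3C[C@@H]3/C(OS(=O)(=O)C(F)(F)F)=C1\[C@@H]2[C@H](C)CCC=C(C)C | intermediate
28 | diol alkenyl triflate: C1–OH, C8–CH2OH, C7–OSO2CF3 | O[C@@H]1C[C@@H](C)[C@@H]2C[C@@H]2/C(OS(=O)(=O)C(F)(F)F)=C(CO)\[C@@H]1[C@H](C)CCC=C(C)C | intermediate
29 | hydroxy butenolide: target skeleton with C1–OH and a (2R)-6-methylhept-5-en-2-yl side chain | O[C@@H]1C[C@@H](C)[C@@H]2C[C@@H]2C2=C(COC2=O)[C@@H]1[C@H](C)CCC=C(C)C | intermediate
30 | C1 acetate of 29 | CC(=O)O[C@@H]1C[C@@H](C)[C@@H]2C[C@@H]2C2=C(COC2=O)[C@@H]1[C@H](C)CCC=C(C)C | intermediate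
31 | CNP0205234.1, the tertiary (E)-allylic hydroperoxide | CC(=O)O[C@@H]1C[C@@H](C)[C@@H]2C[C@@H]2C2=C(COC2=O)[C@@H]1[C@H](C)C/C=C/C(C)(C)OO | target

**Step count and risks**

Total step count: 17. Longest linear sequence: 16 (steps 1–5 and 7–17; step 6 prepares the alkenyl fragment).

Steps most likely to fail:

Step 8. The alkenyllithium may enolise the hindered ketone instead of adding, the silyl group may migrate between the two cis oxygens of the alkoxide, or the alkoxide may fragment and recombine stepwise, which would erode the transfer of alkene geometry to C3 and C4. The fallback sets out from 15 and avoids any free alkoxide during the rearrangement. The (Z)-propenyl group is added as its less basic cerium reagent (17 with CeCl3) and the alkoxide is capped in the flask with Me3SiCl to give the bis-silyl ether F1. A neutral thermal Cope rearrangement (toluene, 110 °C, same boat geometry) gives the bis(silyl enol ether) F2. K2CO3 in MeOH at 0 °C cleaves only the trimethylsilyl enol ether and returns to 20.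

Step 7. The sensitive 1,2-dione may undergo base-induced ring contraction or enolisation, may add the nucleophile twice, or may not discriminate enough between its two carbonyl groups. The fallback sets out from 9 and bypasses the dione. A BF3·OEt2-promoted Mukaiyama aldol addition of 9 to 3-(tert-butyldimethylsilyloxy)propanal, reacting through the less hindered enediol carbon C7 anti to the side chain, gives the 2-(1-hydroxyalkyl)-2-(trimethylsilyloxy)cyclobutanone F3. Dehydration with the Burgess reagent gives the (E)-alkene F4. K2CO3 in MeOH removes the trimethylsilyl group to give the α-hydroxy ketone F5, and t-BuMe2SiOTf with 2,6-lutidine returns to 15.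

Step 9. Hydride delivery to the flexible eight-membered ketone may show poor facial selectivity and favour the C1 epimer. The fallback sets out from 20 and corrects the centre by inversion instead of by reagent control. Reduction under whichever conditions give the epimer cleanly (for example NaBH4 in MeOH) gives the epimeric alcohol F6. Mitsunobu inversion with 4-nitrobenzoic acid (PPh3, diisopropyl azodicarboxylate) gives the inverted ester F7, and K2CO3 in MeOH at 0 °C returns to 21.

Further compounds
F1 | step 8 | bis-silyl ether: C1 trimethylsilyl ether of the cis-dialkenyl cyclobutanol corresponding to 18 | C[Si](C)(C)O[C@]1(/C=C\C)[C@@](O[Si](C)(C)C(C)(C)C)(/C=C/CO[Si](C)(C)C(C)(C)C)C[C@@H]1[C@H](C)CCC=C(C)C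
F2 | step 8 | bis(silyl enol ether): C1 trimethylsilyl enol ether corresponding to 19 | C[Si](C)(C)O/C1=C/[C@@H](C)[C@H](CO[Si](C)(C)C(C)(C)C)/C=C(O[Si](C)(C)C(C)(C)C)\C[C@@H]1[C@H](C)CCC=C(C)C
F3 | step 7 | 2-[3-(tert-butyldimethylsilyloxy)-1-hydroxypropyl]-4-[(2R)-6-methylhept-5-en-2-yl]-2-(trimethylsilyloxy)cyclobutan-1-one (carbinol epimers) | O=C1[C@@](O[Si](C)(C)C)(C(O)CCO[Si](C)(C)C(C)(C)C)C[C@@H]1[C@H](C)CCC=C(C)C
F4 | step 7 | 2-[(E)-3-(tert-butyldimethylsilyloxy)prop-1-enyl]-4-[(2R)-6-methylhept-5-en-2-yl]-2-(trimethylsilyloxy)cyclobutan-1-one | O=C1[C@@](O[Si](C)(C)C)(/C=C/CO[Si](C)(C)C(C)(C)C)C[C@@H]1[C@H](C)CCC=C(C)C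
F5 | step 7 | 2-[(E)-3-(tert-butyldimethylsilyloxy)prop-1-enyl]-2-hydroxy-4-[(2R)-6-methylhept-5-en-2-yl]cyclobutan-1-one | O=C1[C@@](O)(/C=C/CO[Si](C)(C)C(C)(C)C)C[C@@H]1[C@H](C)CCC=C(C)C
F6 | step 9 | C1 epimer of 21 (hydroxyl on the upper face) | O[C@H]1C[C@@H](C)[C@H](CO[Si](C)(C)C(C)(C)C)/C=C(O[Si](C)(C)C(C)(C)C)\C[C@@H]1[C@H](C)CCC=C(C)C
F7 | step 9 | 4-nitrobenzoate of 21 (ester on the lower face) | O=C(O[C@@H]1C[C@@H](C)[C@H](CO[Si](C)(C)C(C)(C)C)/C=C(O[Si](C)(C)C(C)(C)C)\C[C@@H]1[C@H](C)CCC=C(C)C)c1ccc(cc1)[N+](=O)[O-]
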